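## The problem

Compound 20 is a flavone: benzene ring A is fused to 4-pyranone ring C, which carries the 4-(prenyloxy)phenyl ring B at C2 and a methoxy group at C3. Ring A is oxygenated everywhere except C6 (O1 on C8a, OMe on C8, OH on C7 and C5). The route therefore has to tell four ring-A oxygens apart: one becomes the ring oxygen, one is methylated, two end up free. There is no stereocentre and no stereogenic double bond in 20; the only stereochemical question is the geometry of an alkene in an open-chain intermediate. The two methyl ethers (O3, O8) must be placed by construction. Selective methylation of a polyphenolic flavone is not realistic, and oxidising C3 of a finished flavone would collide with the prenyl double bond. The aryl prenyl ether excludes hydrogenolysis, strong Brønsted or Lewis acids, electrophilic halogen and peracid late in the route. The 5,7-diol must be masked by groups that keep ring A electron-rich and come off under mild conditions. The enabling feature is C4a: it is the only unsubstituted ring-A carbon ortho to O1 (the other ortho carbon, C8, bears the methoxy group), and it is ortho to O5 and para to O7. An acyl carbon tethered through O1–C2=C3 can therefore reach only this highly nucleophilic carbon; C6 is equally activated but lies para to O1 and out of reach.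

## Retrosynthesis

**20 ⇒ 19 (two acetal C–O bonds).** The free 5- and 7-hydroxyls are traced back to methoxymethyl ethers in 19. Benzyl ethers would need hydrogenolysis or boron halides, both of which destroy the prenyl ether. Silyl ethers would not survive the basic steps before ring closure, and acyl groups would deactivate ring A. The forward step must remove two acetals without ionising the allylic ether.

**19 ⇒ 16 (C4–C4a).** Cutting the bond between the carbonyl carbon and ring A opens ring C to the β-aryloxyacrylic acid 16, which is activated as acid chloride 17 and acyl triflate 18. The neighbouring cut, O1–C2 (diketone or chalcone logic), would require an intermolecular acylation of a ring with two equally activated free positions and would bring in the 3-methoxy group less directly. With the C4–C4a cut the regiochemistry is decided by which oxygen of ring A is the free phenol. The forward reaction must acylate an acetal-bearing arene in the presence of a prenyl ether, so it has to run without free protic acid.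

**16 ⇒ 15 ⇒ 14 + 7 (vinyl C–O bond, later O1–C2).** Acid 16 comes from methyl ester 15. Cutting the aryl–vinyl ether bond of 15 gives phenol 7 and enol tosylate 14, joined by addition–elimination at the β-carbon of an acrylate. This splits the molecule into a ring-A piece and a ring-B/C3 piece of similar size. The forward step needs a β-leaving group that can be installed under basic conditions, since the prenyl ether is already present.

**14 ⇒ 13 ⇒ 12 ⇒ 10 + 11; 10 ⇒ 8 + 9.** Tosylate 14 is the enol derivative of β-keto ester 13, which already holds the future 3-methoxy group. A crossed Claisen condensation of a 4-alkoxybenzoate with 11 would be one step shorter, but it pits a deactivated benzoate against a self-condensing α-alkoxy enolate. The aldol addition of 11 to aldehyde 10 followed by oxidation of aldol 12 is preferred because each step is dependable. Aldehyde 10 is the prenyl ether of 8, made with bromide 9.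

**7 ⇒ 6 ⇒ 5 ⇒ 3 ⇒ 2 ⇒ 1 (oxygen pattern of ring A).** Phenol 7 needs a methoxy group between a free hydroxyl and an acetal oxygen. The formyl carbon of 1 marks exactly that position. Two acetals go on (2), the remaining hydrogen-bonded hydroxyl is benzylated (3), and the aldehyde is converted into a phenol through formate 4 (5). That phenol is methylated (6) and the benzyl group is removed (7). Each oxygen is differentiated by position, and no selective alkylation of equivalent hydroxyls is needed. The prenyl group is not yet present when hydrogen and peracid are used.

## Roads not taken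

**Alternative 1:** Ring A would be built by a Danheiser benzannulation. The cut runs through C8a–C4a and C5–C6 of the benzene ring. Heating rac-4-methoxy-3-(triisopropylsilyloxy)cyclobut-2-en-1-one A2 with (triisopropylsilyloxy)ethyne A3 would give 2-methoxy-3,5-bis(triisopropylsilyloxy)phenol A1 through vinylketene formation, [2+2] addition, four-electron opening and six-electron closure.
- Merits: the four oxygens arrive already differentiated in one step, with the free phenol exactly where O1 is needed and no benzyl on/off sequence. In that respect it is more elegant than the five-step passage from 1 to 7.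
- Weak points: A1 is only a ring-A building block, so ring C and the C4–C4a bond still have to be made afterwards. A2 and A3 are themselves multistep, sensitive compounds. The aryl silyl ethers of A1 would not survive the carbonate and hydroxide steps needed later and would have to be exchanged.
- Comparison: the chosen plan answers with five routine steps from a commodity aldehyde and protecting groups that serve through to the end.

**Alternative 2:** Ring C would be closed at O1–C2. The ynone 1-[2-hydroxy-3-methoxy-4,6-bis(methoxymethoxy)phenyl]-3-[4-(triisopropylsilyloxy)phenyl]prop-2-yn-1-one A5 would be treated with an electrophilic iodine reagent. The phenol oxygen attacks the activated alkyne in a 6-endo mode to give 3-iodo-8-methoxy-5,7-bis(methoxymethoxy)-2-[4-(triisopropylsilyloxy)phenyl]chromen-4-one A4.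
- Merits: the closure is a dependable heteroatom cyclisation with no alkene-geometry question and no acylium chemistry. In certainty of ring closure it is at least as good as the chosen Friedel–Crafts step.
- Weak points: the C4–C4a bond of A5 must be made by an intermolecular acylation of a ring with two activated free positions. The iodinating reagent can also attack C6 of the electron-rich ring and would add to a prenyl double bond, which is why ring B must carry a silyl placeholder. After A4, four further operations remain: iodine to methoxy at C3, desilylation, prenylation and acetal removal.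
- Comparison: the chosen plan has one step after ring closure, exposes ring A to no halogen electrophile, and brings the C3 methoxy group in with 11.

**Alternative 3:** Three bonds (C4a–C4, C4–C3, O1–C2) would be made at once. 6-Iodo-2-methoxy-3,5-bis(methoxymethoxy)phenol A7, carbon monoxide A9 and 1-ethynyl-4-[(3-methylbut-2-en-1-yl)oxy]benzene A8 would combine under palladium(0) and a secondary amine to give 8-methoxy-5,7-bis(methoxymethoxy)-2-{4-[(3-methylbut-2-en-1-yl)oxy]phenyl}chromen-4-one A6.
- Merits: this is the most convergent road. It tolerates acetals and the prenyl ether, A7 would come from 7 by iodination, and the flavone skeleton is reached in fewer steps than in the chosen plan.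
- Weak points: A6 has hydrogen at C3. Introducing the 3-methoxy group afterwards means oxidising C3 of a flavone that contains a more reactive trisubstituted alkene, followed by methylation. Iodination of 7 must choose between two activated positions. The aryl iodide is electron-rich and flanked on both sides, so oxidative addition would be slow. Five-membered closure to an aurone competes.
- Comparison: the chosen plan is longer to the skeleton but carries the C3 oxygen from the start and needs no late oxidation next to the prenyl group.

Key step: step 12

Remarks on the chemistry (assumptions):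
- The target has no stereocentre and no stereogenic double bond; it is one achiral compound, so "single enantiomer" asks for nothing beyond the constitution.
- Compounds 14–18 are named and drawn as the (E)-isomers (acyl carbon cis to the oxygen substituent on the neighbouring alkene carbon). Any (Z)-isomer formed is carried along, because ionisation in step 12 lets both converge.
- Phenoxides, enolates and carboxylates formed by deprotonation in the flask are treated as the compounds they derive from and are not numbered.

## Route

Step 1
Reactants: 1 2,4,6-trihydroxybenzaldehyde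
Product: 2 2-hydroxy-4,6-bis(methoxymethoxy)benzaldehyde
Conditions: MOMCl (2.2 equiv), i-Pr2NEt, CH2Cl2, 0 °C → rt
Reagents that add atoms: chloromethyl methyl ether, COCCl
Why: O-alkylation (Williamson-type acetal formation); the 4-hydroxyl and one ortho-hydroxyl react, while the last ortho-hydroxyl is held in a hydrogen bond to the aldehyde and is left untouched with two equivalents of reagent.

Step 2
Reactants: 2 2-hydroxy-4,6-bis(methoxymethoxy)benzaldehyde
Product: 3 2-(benzyloxy)-4,6-bis(methoxymethoxy)benzaldehyde
Conditions: BnBr, K2CO3, DMF, 60 °C
Reagents that add atoms: benzyl bromide, BrCc1ccccc1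
Why: Williamson ether synthesis on the chelated phenol under carbonate/DMF heating; the benzyl group marks the oxygen that will later become O1 and can be removed before any alkene is present.

Step 3
Reactants: 3 2-(benzyloxy)-4,6-bis(methoxymethoxy)benzaldehyde
Product: 5 2-(benzyloxy)-4,6-bis(methoxymethoxy)phenol, via aryl formate 4 (not isolated)
Conditions: mCPBA, CH2Cl2, 0 °C → rt; aq. NaHCO3 wash; then K2CO3 (cat.), MeOH, rt
Reagents that add atoms: 3-chloroperoxybenzoic acid, OOC(=O)c1cccc(Cl)c1
Why: Dakin-type Baeyer–Villiger oxidation; the electron-rich trialkoxyaryl group migrates in the Criegee intermediate to give formate 4, which methanolysis cleaves to the phenol. The weak carboxylic acid by-product should not affect the acetals.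

Step 4
Reactants: 5 2-(benzyloxy)-4,6-bis(methoxymethoxy)phenol
Product: 6 1-(benzyloxy)-2-methoxy-3,5-bis(methoxymethoxy)benzene
Conditions: MeI, K2CO3, DMF, rt
Reagents that add atoms: iodomethane, CI
Why: Williamson O-methylation of the only free phenol; this fixes the future 8-methoxy group on the carbon that carried the formyl group.

Step 5
Reactants: 6 1-(benzyloxy)-2-methoxy-3,5-bis(methoxymethoxy)benzene
Product: 7 2-methoxy-3,5-bis(methoxymethoxy)phenol
Conditions: H2 (1 atm), 10% Pd/C, EtOAc, rt
Reagents that add atoms: none
Why: Neutral hydrogenolysis of the benzyl ether; acetals and the methyl ether are inert and no alkene is yet in the molecule.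

Step 6
Reactants: 8 4-hydroxybenzaldehyde; 9 1-bromo-3-methylbut-2-ene (prenyl bromide)
Product: 10 4-[(3-methylbut-2-en-1-yl)oxy]benzaldehyde
Conditions: K2CO3, acetone, reflux
Reagents that add atoms: none
Why: Williamson alkylation of a phenoxide with a primary allylic bromide (SN2); O-alkylation dominates for this acidic, para-acceptor phenol.

Step 7
Reactants: 11 methyl methoxyacetate; 10 4-[(3-methylbut-2-en-1-yl)oxy]benzaldehyde
Product: 12 methyl 3-hydroxy-2-methoxy-3-{4-[(3-methylbut-2-en-1-yl)oxy]phenyl}propanoate (racemic, mixture of syn and anti diastereomers)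
Conditions: LDA, THF, −78 °C; then 10, −78 °C; aq. NH4Cl
Reagents that add atoms: none
Why: Aldol addition of the lithium enolate of 11 to a non-enolisable aromatic aldehyde at low temperature; the two new stereocentres are not controlled, and both are erased in steps 8 and 9.

Step 8
Reactants: 12 methyl 3-hydroxy-2-methoxy-3-{4-[(3-methylbut-2-en-1-yl)oxy]phenyl}propanoate
Product: 13 methyl 2-methoxy-3-{4-[(3-methylbut-2-en-1-yl)oxy]phenyl}-3-oxopropanoate (racemic)
Conditions: Dess–Martin periodinane, CH2Cl2, 0 °C → rt
Reagents that add atoms: none
Why: Dess–Martin oxidation of a benzylic secondary alcohol to the β-keto ester; the periodinane does not attack the trisubstituted alkene or the allyl aryl ether.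

Step 9
Reactants: 13 methyl 2-methoxy-3-{4-[(3-methylbut-2-en-1-yl)oxy]phenyl}-3-oxopropanoate
Product: 14 methyl (E)-2-methoxy-3-{4-[(3-methylbut-2-en-1-yl)oxy]phenyl}-3-(tosyloxy)prop-2-enoate
Conditions: TsCl, TMEDA, LiCl, MeCN, 0 °C → rt
Reagents that add atoms: 4-methylbenzenesulfonyl chloride, Cc1ccc(S(=O)(=O)Cl)cc1
Why: O-sulfonylation of a β-keto ester enolate; the lithium-chelated enolate holds the ketone oxygen cis to the ester carbonyl, so the tosyloxy group should end up cis to the ester, which is (E) here because of the C2 methoxy group. The conditions are basic throughout, which spares the prenyl ether.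

Step 10
Reactants: 14 methyl (E)-2-methoxy-3-{4-[(3-methylbut-2-en-1-yl)oxy]phenyl}-3-(tosyloxy)prop-2-enoate; 7 2-methoxy-3,5-bis(methoxymethoxy)phenol
Product: 15 methyl (E)-2-methoxy-3-[2-methoxy-3,5-bis(methoxymethoxy)phenoxy]-3-{4-[(3-methylbut-2-en-1-yl)oxy]phenyl}prop-2-enoate
Conditions: Cs2CO3, DMF, rt → 50 °C
Reagents that add atoms: none
Why: Nucleophilic vinylic substitution by addition–elimination; the phenoxide of 7 adds to the β-carbon of the sulfonyloxy acrylate and the ester-stabilised carbanion expels tosylate, normally with retention of geometry. This forms the future O1–C2 bond.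

Step 11
Reactants: 15 methyl (E)-2-methoxy-3-[2-methoxy-3,5-bis(methoxymethoxy)phenoxy]-3-{4-[(3-methylbut-2-en-1-yl)oxy]phenyl}prop-2-enoate
Product: 16 (E)-2-methoxy-3-[2-methoxy-3,5-bis(methoxymethoxy)phenoxy]-3-{4-[(3-methylbut-2-en-1-yl)oxy]phenyl}prop-2-enoic acid
Conditions: LiOH·H2O, THF/MeOH/H2O, 40 °C; then 1 M HCl to pH 4, 0 °C
Reagents that add atoms: lithium hydroxide, [Li+].[OH-]
Why: Saponification of the methyl ester by acyl substitution; acetals, both aryl ethers and the prenyl group are stable to hydroxide and to a brief, cold, weakly acidic work-up.

Step 12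
Reactants: 16 (E)-2-methoxy-3-[2-methoxy-3,5-bis(methoxymethoxy)phenoxy]-3-{4-[(3-methylbut-2-en-1-yl)oxy]phenyl}prop-2-enoic acid
Product: 19 3,8-dimethoxy-5,7-bis(methoxymethoxy)-2-{4-[(3-methylbut-2-en-1-yl)oxy]phenyl}-4H-chromen-4-one, via acid chloride 17 (not isolated), via acyl triflate 18 (not isolated)
Conditions: 1-chloro-N,N,2-trimethylprop-1-en-1-amine, 2,6-di-tert-butyl-4-methylpyridine, CH2Cl2, 0 °C → rt; then AgOTf, −40 → 0 °C
Reagents that add atoms: none
Why: The chloroenamine converts acid 16 into acid chloride 17 without releasing hydrogen chloride, and silver triflate then removes chloride to give acyl triflate 18. This ionises readily because the acylium ion has a ketene–oxocarbenium resonance form in which the charge sits on flavone C2 between the aryloxy oxygen and the 4-alkoxyphenyl ring. Ring carbon C4a attacks the acyl carbon and the hindered pyridine takes the proton, so the step is an intramolecular Friedel–Crafts acylation; the closest known reaction type is the acid-mediated cyclisation of β-aryloxycinnamic acids to flavones. Ring C closes in a 6-exo mode at the acyl carbon (exo-trig on 18, exo-dig on the free acylium ion), forming C4–C4a. No stereocentre is created. Regioselectivity is secured by the substrate: C8 carries the methoxy group, C6 is para to the tether and cannot be reached, and ring B is attacked neither through a strained five-membered closure nor at a position meta to its only donor. The acyl carbon must lie cis to the aryloxy group, which the (E)-geometry provides, and the reduced C2–C3 bond order in the delocalised cation should allow a (Z)-isomer to rotate and converge. Buffered, halide-abstracting conditions in place of a strong Lewis or Brønsted acid are what should let the two acetals and the prenyl ether survive.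

Step 13
Reactants: 19 3,8-dimethoxy-5,7-bis(methoxymethoxy)-2-{4-[(3-methylbut-2-en-1-yl)oxy]phenyl}-4H-chromen-4-one
Product: 20 5,7-dihydroxy-3,8-dimethoxy-2-{4-[(3-methylbut-2-en-1-yl)oxy]phenyl}-4H-chromen-4-one
Conditions: HCl (1.25 M in MeOH), THF, 0 °C → rt
Reagents that add atoms: none
Why: Acid-catalysed transacetalisation of the two aryl methoxymethyl ethers through oxocarbenium ions; the 5-O-acetal peri to the carbonyl should go first. Acetal cleavage should be much faster than ionisation of, or addition to, the prenyl ether under dilute acid at low temperature.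

## Compound list

1 | 2,4,6-trihydroxybenzaldehyde | O=Cc1c(O)cc(O)cc1O | starting material
2 | 2-hydroxy-4,6-bis(methoxymethoxy)benzaldehyde | O=Cc1c(O)cc(OCOC)cc1OCOC | intermediate
3 | 2-(benzyloxy)-4,6-bis(methoxymethoxy)benzaldehyde | O=Cc1c(OCc2ccccc2)cc(OCOC)cc1OCOC | intermediate
4 | 2-(benzyloxy)-4,6-bis(methoxymethoxy)phenyl formate | O=COc1c(OCc2ccccc2)cc(OCOC)cc1OCOC | intermediate
5 | 2-(benzyloxy)-4,6-bis(methoxymethoxy)phenol | Oc1c(OCc2ccccc2)cc(OCOC)cc1OCOC | intermediate
6 | 1-(benzyloxy)-2-methoxy-3,5-bis(methoxymethoxy)benzene | COc1c(OCc2ccccc2)cc(OCOC)cc1OCOC | intermediate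
7 | 2-methoxy-3,5-bis(methoxymethoxy)phenol | COc1c(O)cc(OCOC)cc1OCOC | intermediate
8 | 4-hydroxybenzaldehyde | O=Cc1ccc(O)cc1 | starting material
9 | 1-bromo-3-methylbut-2-ene (prenyl bromide) | CC(C)=CCBr | starting material
10 | 4-[(3-methylbut-2-en-1-yl)oxy]benzaldehyde | O=Cc1ccc(OCC=C(C)C)cc1 | intermediate
11 | methyl methoxyacetate | COCC(=O)OC | starting material
12 | methyl 3-hydroxy-2-methoxy-3-{4-[(3-methylbut-2-en-1-yl)oxy]phenyl}propanoate (racemic, syn/anti mixture) | COC(=O)C(OC)C(O)c1ccc(OCC=C(C)C)cc1 | intermediate
13 | methyl 2-methoxy-3-{4-[(3-methylbut-2-en-1-yl)oxy]phenyl}-3-oxopropanoate (racemic) | COC(=O)C(OC)C(=O)c1ccc(OCC=C(C)C)cc1 | intermediate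
14 | methyl (E)-2-methoxy-3-{4-[(3-methylbut-2-en-1-yl)oxy]phenyl}-3-(tosyloxy)prop-2-enoate | COC(=O)/C(OC)=C(\OS(=O)(=O)c1ccc(C)cc1)c1ccc(OCC=C(C)C)cc1 | intermediate
15 | methyl (E)-2-methoxy-3-[2-methoxy-3,5-bis(methoxymethoxy)phenoxy]-3-{4-[(3-methylbut-2-en-1-yl)oxy]phenyl}prop-2-enoate | COC(=O)/C(OC)=C(\Oc1cc(OCOC)cc(OCOC)c1OC)c1ccc(OCC=C(C)C)cc1 | intermediate
16 | (E)-2-methoxy-3-[2-methoxy-3,5-bis(methoxymethoxy)phenoxy]-3-{4-[(3-methylbut-2-en-1-yl)oxy]phenyl}prop-2-enoic acid | OC(=O)/C(OC)=C(\Oc1cc(OCOC)cc(OCOC)c1OC)c1ccc(OCC=C(C)C)cc1 | intermediate
17 | (E)-2-methoxy-3-[2-methoxy-3,5-bis(methoxymethoxy)phenoxy]-3-{4-[(3-methylbut-2-en-1-yl)oxy]phenyl}prop-2-enoyl chloride | ClC(=O)/C(OC)=C(\Oc1cc(OCOC)cc(OCOC)c1OC)c1ccc(OCC=C(C)C)cc1 | intermediate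
18 | (E)-2-methoxy-3-[2-methoxy-3,5-bis(methoxymethoxy)phenoxy]-3-{4-[(3-methylbut-2-en-1-yl)oxy]phenyl}prop-2-enoic trifluoromethanesulfonic anhydride | O=C(OS(=O)(=O)C(F)(F)F)/C(OC)=C(\Oc1cc(OCOC)cc(OCOC)c1OC)c1ccc(OCC=C(C)C)cc1 | intermediate
19 | 3,8-dimethoxy-5,7-bis(methoxymethoxy)-2-{4-[(3-methylbut-2-en-1-yl)oxy]phenyl}-4H-chromen-4-one | COc1c(-c2ccc(OCC=C(C)C)cc2)oc2c(OC)c(OCOC)cc(OCOC)c2c1=O | intermediate
20 | 5,7-dihydroxy-3,8-dimethoxy-2-{4-[(3-methylbut-2-en-1-yl)oxy]phenyl}-4H-chromen-4-one | COc1c(-c2ccc(OCC=C(C)C)cc2)oc2c(OC)c(O)cc(O)c2c1=O | target

## Step count and risks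

Total steps: 13. Longest linear sequence: 9 steps (1 → 2 → 3 → 5 → 6 → 7 → 15 → 16 → 19 → 20). The ring-B branch (8 → 10 → 12 → 13 → 14) has 4 steps before the union in step 10.

**Step 12 (key step).** The main danger is that ring closure is slower than acid-induced loss of an acetal or the prenyl group if buffering is incomplete, or that ionisation stalls at the acid chloride so that work-up only returns 16. A (Z)-configured acyl species that does not ionise could not reach C4a at all. Fallback by polarity reversal, forming the same C4–C4a bond with an aryl anion and no acid: phenol 7 would be brominated ortho to the hydroxyl (NBS, catalytic i-Pr2NH, CH2Cl2) to give 6-bromo-2-methoxy-3,5-bis(methoxymethoxy)phenol F1. Its phenoxide would displace the tosylate of 14 (Cs2CO3, DMF) to give methyl (E)-3-[2-bromo-6-methoxy-3,5-bis(methoxymethoxy)phenoxy]-2-methoxy-3-{4-[(3-methylbut-2-en-1-yl)oxy]phenyl}prop-2-enoate F2. Bromine–lithium exchange (t-BuLi, THF, −100 → −78 °C) followed by Parham-type attack of the aryllithium on the neighbouring methyl ester would close ring C and rejoin the route at 19. This variant requires the (E)-geometry and a selective ortho-bromination, which is why it is the reserve and not the first choice.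

**Step 10.** The phenoxide may attack sulfur instead of carbon (sulfonyl transfer back to the enolate of 13), or addition to the hindered, donor-substituted β-carbon may be too slow. Fallback with a leaving group that has no electrophilic heteroatom: keto ester 13 would be converted with dichlorotriphenylphosphorane and Et3N in MeCN into methyl (E)-3-chloro-2-methoxy-3-{4-[(3-methylbut-2-en-1-yl)oxy]phenyl}prop-2-enoate F3 (either geometry is usable). The classical addition–elimination of the phenoxide of 7 on this β-chloroacrylate (Cs2CO3, DMF) would return to the route at 15.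

**Step 13.** Partial ionisation of the allylic ether to a prenyl cation, or addition of HCl or methanol across the trisubstituted alkene, may set in while the slower 7-O-acetal is still being cleaved. Fallback without protic acid: 19 would be treated with triethylsilyl triflate and 2,2'-bipyridyl in MeCN, which exchanges aryl methoxymethyl ethers for silyl ethers, to give 3,8-dimethoxy-2-{4-[(3-methylbut-2-en-1-yl)oxy]phenyl}-5,7-bis(triethylsilyloxy)-4H-chromen-4-one F4. Buffered fluoride (TBAF, AcOH, THF) would then release 20.

**Step 11.** Hydroxide may add to the β-carbon of the aryloxyacrylate and expel the phenoxide of 7 (reverse of step 10), or hydrolysis of the twisted, tetrasubstituted ester may be sluggish. Fallback that attacks the methyl carbon instead of the acyl carbon: 15 would be heated with lithium iodide in ethyl acetate (SN2 dealkylation of the methyl ester), and mild acidification of the lithium carboxylate would return to the route at 16. No new compound is involved.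

## Further compounds

F1 | step 12 | 6-bromo-2-methoxy-3,5-bis(methoxymethoxy)phenol | COc1c(O)c(Br)c(OCOC)cc1OCOC
F2 | step 12 | methyl (E)-3-[2-bromo-6-methoxy-3,5-bis(methoxymethoxy)phenoxy]-2-methoxy-3-{4-[(3-methylbut-2-en-1-yl)oxy]phenyl}prop-2-enoate | COC(=O)/C(OC)=C(\Oc1c(Br)c(OCOC)cc(OCOC)c1OC)c1ccc(OCC=C(C)C)cc1
F3 | step 10 | methyl (E)-3-chloro-2-methoxy-3-{4-[(3-methylbut-2-en-1-yl)oxy]phenyl}prop-2-enoate | COC(=O)/C(OC)=C(\Cl)c1ccc(OCC=C(C)C)cc1
F4 | step 13 | 3,8-dimethoxy-2-{4-[(3-methylbut-2-en-1-yl)oxy]phenyl}-5,7-bis(triethylsilyloxy)-4H-chromen-4-one | COc1c(-c2ccc(OCC=C(C)C)cc2)oc2c(OC)c(O[Si](CC)(CC)CC)cc(O[Si](CC)(CC)CC)c2c1=O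
F0 | step 11 | none | none
A1 | alternative 1 | 2-methoxy-3,5-bis(triisopropylsilyloxy)phenol | COc1c(O)cc(O[Si](C(C)C)(C(C)C)C(C)C)cc1O[Si](C(C)C)(C(C)C)C(C)C
A2 | alternative 1 | rac-4-methoxy-3-(triisopropylsilyloxy)cyclobut-2-en-1-one | COC1C(O[Si](C(C)C)(C(C)C)C(C)C)=CC1=O
A3 | alternative 1 | (triisopropylsilyloxy)ethyne | C#CO[Si](C(C)C)(C(C)C)C(C)C
A4 | alternative 2 | 3-iodo-8-methoxy-5,7-bis(methoxymethoxy)-2-[4-(triisopropylsilyloxy)phenyl]chromen-4-one | COCOc1cc(OCOC)c2c(=O)c(I)c(-c3ccc(O[Si](C(C)C)(C(C)C)C(C)C)cc3)oc2c1OC
A5 | alternative 2 | 1-[2-hydroxy-3-methoxy-4,6-bis(methoxymethoxy)phenyl]-3-[4-(triisopropylsilyloxy)phenyl]prop-2-yn-1-one | O=C(C#Cc1ccc(O[Si](C(C)C)(C(C)C)C(C)C)cc1)c1c(O)c(OC)c(OCOC)cc1OCOC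
A6 | alternative 3 | 8-methoxy-5,7-bis(methoxymethoxy)-2-{4-[(3-methylbut-2-en-1-yl)oxy]phenyl}chromen-4-one | O=c1cc(-c2ccc(OCC=C(C)C)cc2)oc2c(OC)c(OCOC)cc(OCOC)c12
A7 | alternative 3 | 6-iodo-2-methoxy-3,5-bis(methoxymethoxy)phenol | COc1c(O)c(I)c(OCOC)cc1OCOC
A8 | alternative 3 | 1-ethynyl-4-[(3-methylbut-2-en-1-yl)oxy]benzene | C#Cc1ccc(OCC=C(C)C)cc1
A9 | alternative 3 | carbon monoxide | [C-]#[O+]
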